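**Plan**
- Cuts: after removal of the acetates, O-methyl groups and ester, ring A is opened at C8–C9 and C6–C7 to a ring-B-fused 3-carbomethoxy-2-pyrone and 1,1,2-trimethoxyethene. The pyrone is cut at C5–C10 and its ring C–O bond to a cyclohexanone and dimethyl methoxymethylenemalonate. The side chain is cut at C18–O and C12–C13.
- Forward order: ring B is taken intact from (R)-carvone. The C13–C16 unit is joined at C12 by a copper-catalysed Grignard coupling, O18 is added by hydroboration, the pyrone ring is built on C9/C10, and ring A is formed last.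
- Enabling feature: ring A is a pentasubstituted benzene with the C19 carboxyl on C6, hydroxyls on C7 and C8 in a row and one hydrogen on C5. It is fused at C9–C10 to the trans-1,4-disubstituted ring B (C1–C4, C10, C9 are the carvone ring). This is the pattern a carboxylated 2-pyrone and a trialkoxyethene leave after loss of CO2 and an alcohol.
- Stereochemistry: C4 from (R)-carvone, C1 by equilibrating protonation to the trans ketone, C15 from methyl (R)-3-hydroxy-2-methylpropanoate (Roche ester), C11 by a ligand-controlled copper hydride hydroboration. The key step leaves no new stereocentre.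

Key step: step 14

Numbering used below: C1 (ring CH with methyl C20), C2, C3 (ring CH2), C4 (ring CH with the side chain), C5 (arene CH), C6 (arene C with carboxyl C19), C7, C8 (arene C–O), C9 (arene C bonded to C1), C10 (arene C bonded to C4), C11 (CH with C18H2O), C12–C14 (CH2), C15 (CH with methyl C17 and C16H2O). TBDPS = tert-butyldiphenylsilyl.

Assumption (step 10): the (R)-ligand is taken to deliver hydride to the face of C11 that gives the 11S alcohol; the sense depends on the ligand alone, so the (S)-ligand is used if a trial run shows the opposite.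

Assumption (reagent 23): 1,1,2-trimethoxyethene is taken as a purchasable reagent and enters as a starting material.

Step 1
Reactants: 1 methyl (R)-3-hydroxy-2-methylpropanoate
Product: 2 methyl (R)-3-[(tert-butyldiphenylsilyl)oxy]-2-methylpropanoate
Conditions: TBDPSCl, imidazole, DMF, 0 → 25 °C
Reagents that add atoms: tert-butyl(chloro)diphenylsilane, CC(C)(C)[Si](Cl)(c1ccccc1)c1ccccc1
Why: Imidazole-mediated silyl ether formation on a primary alcohol is routine and leaves the α-stereocentre untouched; TBDPS is chosen because it should outlast the later ketal hydrolysis.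

Step 2
Reactants: 2 methyl (R)-3-[(tert-butyldiphenylsilyl)oxy]-2-methylpropanoate
Product: 3 (R)-3-[(tert-butyldiphenylsilyl)oxy]-2-methylpropanal
Conditions: i-Bu2AlH, CH2Cl2, −78 °C; aq. potassium sodium tartrate
Reagents that add atoms: none
Why: Partial ester reduction stops at the aluminium hemiacetal at −78 °C and releases the aldehyde on work-up; the aldehyde is used at once so that its α-stereocentre should not epimerise.

Step 3
Reactants: 3 (R)-3-[(tert-butyldiphenylsilyl)oxy]-2-methylpropanal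
Product: 4 (S)-tert-butyl[(2-methylbut-3-en-1-yl)oxy]diphenylsilane
Conditions: Ph3PCH3Br, KN(SiMe3)2, THF, 0 °C; then 3, −78 → 0 °C
Reagents that add atoms: methyltriphenylphosphonium bromide, C[P+](c1ccccc1)(c1ccccc1)c1ccccc1.[Br-]
Why: Wittig methylenation with the preformed non-stabilised ylide adds C13 at low temperature without epimerising the α-centre (the descriptor changes from R to S only through the priority change).

Step 4
Reactants: 4 (S)-tert-butyl[(2-methylbut-3-en-1-yl)oxy]diphenylsilane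
Product: 6 (S)-4-[(tert-butyldiphenylsilyl)oxy]-3-methylbutan-1-ol, via B-alkyl-9-BBN adduct 5 (not isolated)
Conditions: 9-BBN, THF, 0 → 25 °C; then NaOH, H2O2, H2O, 0 → 25 °C
Reagents that add atoms: hydrogen peroxide, OO
Why: Anti-Markovnikov hydroboration–oxidation of a monosubstituted alkene with 9-BBN places the hydroxyl on the terminal carbon C13.

Step 5
Reactants: 6 (S)-4-[(tert-butyldiphenylsilyl)oxy]-3-methylbutan-1-ol
Product: 7 (S)-(4-bromo-2-methylbutoxy)(tert-butyl)diphenylsilane
Conditions: CBr4, PPh3, CH2Cl2, 0 °C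
Reagents that add atoms: carbon tetrabromide, BrC(Br)(Br)Br
Why: Appel bromination converts the primary alcohol into the bromide under neutral conditions that spare the silyl ether.

Step 6
Reactants: 8 (R)-carvone
Product: 10 (2R,5R)-2-methyl-5-(prop-1-en-2-yl)cyclohexan-1-one (trans-dihydrocarvone), via lithium enolate 9 (not isolated)
Conditions: LiBH(s-Bu)3, THF, −78 °C; H2O; then NaOMe (cat.), MeOH, 25 °C
Reagents that add atoms: none
Why: The hindered borohydride adds hydride 1,4 to the β-unsubstituted enone (conjugate reduction) without touching the isopropenyl group, and protonation of enolate 9 followed by base equilibration should settle C1 trans (diequatorial) to C4, which is carried over from carvone.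

Step 7
Reactants: 10 (2R,5R)-2-methyl-5-(prop-1-en-2-yl)cyclohexan-1-one
Product: 11 (6R,9R)-6-methyl-9-(prop-1-en-2-yl)-1,4-dioxaspiro[4.5]decane
Conditions: ethylene glycol, PPTS (cat.), benzene, reflux, Dean–Stark
Reagents that add atoms: ethylene glycol, OCCO
Why: Acid-catalysed acetalisation with removal of water masks the ketone against the Grignard and copper hydride steps, and any enolisation at C1 is under thermodynamic control and returns the trans isomer.

Step 8
Reactants: 11 (6R,9R)-6-methyl-9-(prop-1-en-2-yl)-1,4-dioxaspiro[4.5]decane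
Product: 12 (6R,9R)-9-(3-chloroprop-1-en-2-yl)-6-methyl-1,4-dioxaspiro[4.5]decane
Conditions: Ca(OCl)2, solid CO2, CH2Cl2/H2O, 0 °C
Reagents that add atoms: calcium hypochlorite, [Ca+2].[O-]Cl.[O-]Cl
Why: Hypochlorous acid formed in the flask chlorinates the 1,1-disubstituted alkene in an ene-type allylic chlorination with transposition of the double bond, the usual way to functionalise the isopropenyl methyl group of p-menthanes.

Step 9
Reactants: 12 (6R,9R)-9-(3-chloroprop-1-en-2-yl)-6-methyl-1,4-dioxaspiro[4.5]decane; 7 (S)-(4-bromo-2-methylbutoxy)(tert-butyl)diphenylsilane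
Product: 14 tert-butyl({(S)-2-methyl-6-[(6R,9R)-6-methyl-1,4-dioxaspiro[4.5]decan-9-yl]hept-6-en-1-yl}oxy)diphenylsilane, via Grignard reagent 13 (not isolated)
Conditions: 7, Mg, THF, 40 °C; then 12, Li2CuCl4 (cat.), THF, −20 → 0 °C
Reagents that add atoms: none
Why: Copper-catalysed coupling of a primary alkyl Grignard reagent with an allylic chloride forms C12–C13, and because the 2-substituted allyl unit is symmetric the direct and the allylic (SN2') mode of attack give the same product.

Step 10
Reactants: 14 tert-butyl({(S)-2-methyl-6-[(6R,9R)-6-methyl-1,4-dioxaspiro[4.5]decan-9-yl]hept-6-en-1-yl}oxy)diphenylsilane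
Product: 16 (2S,6S)-7-[(tert-butyldiphenylsilyl)oxy]-6-methyl-2-[(6R,9R)-6-methyl-1,4-dioxaspiro[4.5]decan-9-yl]heptan-1-ol, via pinacol boronate 15 (not isolated)
Conditions: CuCl (cat.), (R)-DTBM-SEGPHOS (cat.), NaOtBu (cat.), HBpin, toluene, 25 °C; then NaOH, H2O2, THF/H2O, 0 °C
Reagents that add atoms: hydrogen peroxide, OO
Why: The ligated monovalent copper hydride adds across the unactivated 1,1-disubstituted alkene with copper on terminal C18 and hydride on C11 (enantioselective CuH-catalysed anti-Markovnikov hydroboration), so C11 is set by the chiral bisphosphine, which tells the branched ring substituent from the linear chain, while the substrate itself should exert little bias because C4 is flanked by two CH2 groups; oxidation of the C–B bond then gives the alcohol.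

Step 11
Reactants: 16 (2S,6S)-7-[(tert-butyldiphenylsilyl)oxy]-6-methyl-2-[(6R,9R)-6-methyl-1,4-dioxaspiro[4.5]decan-9-yl]heptan-1-ol
Product: 17 (6R,9R)-9-{(2S,6S)-1,7-bis[(tert-butyldiphenylsilyl)oxy]-6-methylheptan-2-yl}-6-methyl-1,4-dioxaspiro[4.5]decane
Conditions: TBDPSCl, imidazole, DMF, 25 °C
Reagents that add atoms: tert-butyl(chloro)diphenylsilane, CC(C)(C)[Si](Cl)(c1ccccc1)c1ccccc1
Why: Silyl ether formation on the primary C18 hydroxyl gives both chain oxygens the same robust protecting group for the enolate and thermal steps.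

Step 12
Reactants: 17 (6R,9R)-9-{(2S,6S)-1,7-bis[(tert-butyldiphenylsilyl)oxy]-6-methylheptan-2-yl}-6-methyl-1,4-dioxaspiro[4.5]decane
Product: 18 (2R,5R)-5-{(2S,6S)-1,7-bis[(tert-butyldiphenylsilyl)oxy]-6-methylheptan-2-yl}-2-methylcyclohexan-1-one
Conditions: PPTS, acetone/H2O (10:1), 60 °C
Reagents that add atoms: water, O
Why: Mild acid-catalysed hydrolysis of the dioxolane frees the C9 ketone, and TBDPS ethers are stable to pyridinium tosylate.

Step 13
Reactants: 18 (2R,5R)-5-{(2S,6S)-1,7-bis[(tert-butyldiphenylsilyl)oxy]-6-methylheptan-2-yl}-2-methylcyclohexan-1-one; 19 dimethyl 2-(methoxymethylidene)propanedioate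
Product: 22 methyl (5S,8R)-5-{(2S,6S)-1,7-bis[(tert-butyldiphenylsilyl)oxy]-6-methylheptan-2-yl}-8-methyl-2-oxo-5,6,7,8-tetrahydro-2H-chromene-3-carboxylate, via lithium enolate 20 (not isolated), via alkylidenemalonate 21 (not isolated)
Conditions: LiN(i-Pr)2, THF, −78 °C; then 19, −78 → 25 °C; aq. NH4Cl; then TsOH·H2O (cat.), toluene, 80 °C
Reagents that add atoms: none
Why: Kinetic deprotonation takes the less substituted C10 methylene, the enolate adds to the β-methoxyacrylate unit and expels methoxide (addition–elimination), and the enol oxygen on C9 then lactonises onto one ester with loss of methanol (2-pyrone annulation of a ketone enolate with an alkoxymethylenemalonate); the transient C10 centre of 21 is lost on enolisation.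

Step 14
Reactants: 22 methyl (5S,8R)-5-{(2S,6S)-1,7-bis[(tert-butyldiphenylsilyl)oxy]-6-methylheptan-2-yl}-8-methyl-2-oxo-5,6,7,8-tetrahydro-2H-chromene-3-carboxylate; 23 1,1,2-trimethoxyethene
Product: 26 methyl (5R,8S)-8-{(2S,6S)-1,7-bis[(tert-butyldiphenylsilyl)oxy]-6-methylheptan-2-yl}-3,4-dimethoxy-5-methyl-5,6,7,8-tetrahydronaphthalene-2-carboxylate, via bridged lactone cycloadduct 24 (not isolated), via trimethoxycyclohexadiene 25 (not isolated)
Conditions: 23 (5 equiv), toluene, 140 °C, sealed tube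
Reagents that add atoms: none
Why: The ester-bearing pyrone is an electron-poor diene (C6=C5–C10=C9) and the trialkoxyethene an electron-rich 2π partner, so an inverse-electron-demand Diels–Alder reaction forms C8–C9 and C6–C7 to give bridged lactone 24, which expels CO2 by retro-[4+2] to diene 25 and then loses methanol by 1,2-elimination to the arene. The closest known reaction type is the thermal benzannulation of 3-carbomethoxy-2-pyrones with ketene acetals to give ortho-alkoxybenzoates. Ring A is closed intermolecularly as a six-membered carbocycle by [4+2] cycloaddition, both σ bonds forming in one asynchronous step led by C8–C9, and aromatisation makes the closure irreversible. No new stereocentre survives, since the sp3 centres at C6, C8 and C9 of 24 are erased, and C1, C4, C11 and C15 are spectators under neutral heating. The step needs regioselectivity, which the ester on C6 secures by making C9 the vinylogous acceptor terminus, so that the nucleophilic CH(OMe) carbon of 23 bonds there and the acetal carbon bonds to C6, placing both oxygens next to the ester. Chemoselectivity should follow because no other π system in 22 is electron-poor enough to react with the ketene acetal and the silyl ethers are inert to neutral heat.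

Step 15
Reactants: 26 methyl (5R,8S)-8-{(2S,6S)-1,7-bis[(tert-butyldiphenylsilyl)oxy]-6-methylheptan-2-yl}-3,4-dimethoxy-5-methyl-5,6,7,8-tetrahydronaphthalene-2-carboxylate
Product: 27 methyl (5R,8S)-8-[(2S,6S)-1,7-dihydroxy-6-methylheptan-2-yl]-3,4-dimethoxy-5-methyl-5,6,7,8-tetrahydronaphthalene-2-carboxylate
Conditions: Bu4NF, THF, 25 °C
Reagents that add atoms: none
Why: Fluoride cleaves both Si–O bonds (desilylation) without affecting the ester or the aryl methyl ethers, and it must precede BBr3, which would turn silyl ethers into bromides.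

Step 16
Reactants: 27 methyl (5R,8S)-8-[(2S,6S)-1,7-dihydroxy-6-methylheptan-2-yl]-3,4-dimethoxy-5-methyl-5,6,7,8-tetrahydronaphthalene-2-carboxylate
Product: 28 (5R,8S)-8-[(2S,6S)-1,7-dihydroxy-6-methylheptan-2-yl]-3,4-dimethoxy-5-methyl-5,6,7,8-tetrahydronaphthalene-2-carboxylic acid
Conditions: LiOH·H2O, THF/MeOH/H2O, 50 °C; then 1 M HCl
Reagents that add atoms: lithium hydroxide, [Li+].[OH-]
Why: Saponification of the methyl benzoate is done while the phenols are still methylated, so that no air-sensitive catecholate is exposed to hot base.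

Step 17
Reactants: 28 (5R,8S)-8-[(2S,6S)-1,7-dihydroxy-6-methylheptan-2-yl]-3,4-dimethoxy-5-methyl-5,6,7,8-tetrahydronaphthalene-2-carboxylic acid
Product: 29 (5R,8S)-8-[(2S,6S)-1,7-dihydroxy-6-methylheptan-2-yl]-3,4-dihydroxy-5-methyl-5,6,7,8-tetrahydronaphthalene-2-carboxylic acid
Conditions: BBr3, CH2Cl2, −78 → 0 °C; then H2O
Reagents that add atoms: none
Why: Lewis-acid O-demethylation, in which boron coordinates each aryl ether oxygen and bromide removes the methyl group, whereas the borate esters of the two β-branched primary alcohols resist bromide displacement at low temperature and are hydrolysed back on work-up.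

Step 18
Reactants: 29 (5R,8S)-8-[(2S,6S)-1,7-dihydroxy-6-methylheptan-2-yl]-3,4-dihydroxy-5-methyl-5,6,7,8-tetrahydronaphthalene-2-carboxylic acid
Product: 30 (5R,8S)-8-[(2S,6S)-1,7-diacetoxy-6-methylheptan-2-yl]-3,4-dihydroxy-5-methyl-5,6,7,8-tetrahydronaphthalene-2-carboxylic acid
Conditions: vinyl acetate, immobilised Candida antarctica lipase B, THF, 40 °C
Reagents that add atoms: vinyl acetate, CC(=O)OC=C
Why: Lipase-catalysed transesterification with an enol ester acylates primary aliphatic hydroxyls but not phenols or the carboxylic acid and is made irreversible by tautomerisation of vinyl alcohol to acetaldehyde, so only O16 and O18 should be acetylated.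

**Compound list**
1 | methyl (R)-3-hydroxy-2-methylpropanoate | COC(=O)[C@H](C)CO | starting material
2 | methyl (R)-3-[(tert-butyldiphenylsilyl)oxy]-2-methylpropanoate | CC(C)(C)[Si](c1ccccc1)(c1ccccc1)OC[C@@H](C)C(=O)OC | intermediate
3 | (R)-3-[(tert-butyldiphenylsilyl)oxy]-2-methylpropanal | CC(C)(C)[Si](c1ccccc1)(c1ccccc1)OC[C@@H](C)C=O | intermediate
4 | (S)-tert-butyl[(2-methylbut-3-en-1-yl)oxy]diphenylsilane | CC(C)(C)[Si](c1ccccc1)(c1ccccc1)OC[C@@H](C)C=C | intermediate
5 | 9-{(S)-4-[(tert-butyldiphenylsilyl)oxy]-3-methylbutyl}-9-borabicyclo[3.3.1]nonane | CC(C)(C)[Si](c1ccccc1)(c1ccccc1)OC[C@@H](C)CCB1C2CCCC1CCC2 | intermediate (not isolated)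
6 | (S)-4-[(tert-butyldiphenylsilyl)oxy]-3-methylbutan-1-ol | CC(C)(C)[Si](c1ccccc1)(c1ccccc1)OC[C@@H](C)CCO | intermediate
7 | (S)-(4-bromo-2-methylbutoxy)(tert-butyl)diphenylsilane | CC(C)(C)[Si](c1ccccc1)(c1ccccc1)OC[C@@H](C)CCBr | intermediate
8 | (R)-carvone, (R)-2-methyl-5-(prop-1-en-2-yl)cyclohex-2-en-1-one | CC1=CC[C@H](CC1=O)C(C)=C | starting material
9 | lithium (R)-2-methyl-5-(prop-1-en-2-yl)cyclohex-1-en-1-olate | CC(=C)[C@@H]1CCC(C)=C(O[Li])C1 | intermediate (not isolated)
10 | (2R,5R)-2-methyl-5-(prop-1-en-2-yl)cyclohexan-1-one (trans-dihydrocarvone) | CC(=C)[C@@H]1CC[C@@H](C)C(=O)C1 | intermediate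
11 | (6R,9R)-6-methyl-9-(prop-1-en-2-yl)-1,4-dioxaspiro[4.5]decane | CC(=C)[C@@H]1CC[C@@H](C)C2(C1)OCCO2 | intermediate
12 | (6R,9R)-9-(3-chloroprop-1-en-2-yl)-6-methyl-1,4-dioxaspiro[4.5]decane | ClCC(=C)[C@@H]1CC[C@@H](C)C2(C1)OCCO2 | intermediate
13 | {(S)-4-[(tert-butyldiphenylsilyl)oxy]-3-methylbutyl}magnesium bromide | CC(C)(C)[Si](c1ccccc1)(c1ccccc1)OC[C@@H](C)CC[Mg]Br | intermediate (not isolated)
14 | tert-butyl({(S)-2-methyl-6-[(6R,9R)-6-methyl-1,4-dioxaspiro[4.5]decan-9-yl]hept-6-en-1-yl}oxy)diphenylsilane | CC(C)(C)[Si](c1ccccc1)(c1ccccc1)OC[C@@H](C)CCCC(=C)[C@@H]1CC[C@@H](C)C2(C1)OCCO2 | intermediate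
15 | 2-{(2S,6S)-7-[(tert-butyldiphenylsilyl)oxy]-6-methyl-2-[(6R,9R)-6-methyl-1,4-dioxaspiro[4.5]decan-9-yl]heptyl}-4,4,5,5-tetramethyl-1,3,2-dioxaborolane | CC(C)(C)[Si](c1ccccc1)(c1ccccc1)OC[C@@H](C)CCC[C@H](CB3OC(C)(C)C(C)(C)O3)[C@@H]1CC[C@@H](C)C2(C1)OCCO2 | intermediate (not isolated)
16 | (2S,6S)-7-[(tert-butyldiphenylsilyl)oxy]-6-methyl-2-[(6R,9R)-6-methyl-1,4-dioxaspiro[4.5]decan-9-yl]heptan-1-ol | CC(C)(C)[Si](c1ccccc1)(c1ccccc1)OC[C@@H](C)CCC[C@H](CO)[C@@H]1CC[C@@H](C)C2(C1)OCCO2 | intermediate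
17 | (6R,9R)-9-{(2S,6S)-1,7-bis[(tert-butyldiphenylsilyl)oxy]-6-methylheptan-2-yl}-6-methyl-1,4-dioxaspiro[4.5]decane | CC(C)(C)[Si](c1ccccc1)(c1ccccc1)OC[C@@H](C)CCC[C@H](CO[Si](c1ccccc1)(c1ccccc1)C(C)(C)C)[C@@H]1CC[C@@H](C)C2(C1)OCCO2 | intermediate
18 | (2R,5R)-5-{(2S,6S)-1,7-bis[(tert-butyldiphenylsilyl)oxy]-6-methylheptan-2-yl}-2-methylcyclohexan-1-one | CC(C)(C)[Si](c1ccccc1)(c1ccccc1)OC[C@@H](C)CCC[C@H](CO[Si](c1ccccc1)(c1ccccc1)C(C)(C)C)[C@@H]1CC[C@@H](C)C(=O)C1 | intermediate
19 | dimethyl 2-(methoxymethylidene)propanedioate (dimethyl methoxymethylenemalonate) | COC=C(C(=O)OC)C(=O)OC | starting material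
20 | lithium (3S,6R)-3-{(2S,6S)-1,7-bis[(tert-butyldiphenylsilyl)oxy]-6-methylheptan-2-yl}-6-methylcyclohex-1-en-1-olate | CC(C)(C)[Si](c1ccccc1)(c1ccccc1)OC[C@@H](C)CCC[C@H](CO[Si](c1ccccc1)(c1ccccc1)C(C)(C)C)[C@@H]1CC[C@@H](C)C(O[Li])=C1 | intermediate (not isolated)
21 | dimethyl 2-({(3R,6S)-6-{(2S,6S)-1,7-bis[(tert-butyldiphenylsilyl)oxy]-6-methylheptan-2-yl}-3-methyl-2-oxocyclohexyl}methylidene)propanedioate, ring carbon C10 unassigned | CC(C)(C)[Si](c1ccccc1)(c1ccccc1)OC[C@@H](C)CCC[C@H](CO[Si](c1ccccc1)(c1ccccc1)C(C)(C)C)[C@@H]1CC[C@@H](C)C(=O)C1C=C(C(=O)OC)C(=O)OC | intermediate (not isolated)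
22 | methyl (5S,8R)-5-{(2S,6S)-1,7-bis[(tert-butyldiphenylsilyl)oxy]-6-methylheptan-2-yl}-8-methyl-2-oxo-5,6,7,8-tetrahydro-2H-chromene-3-carboxylate | CC(C)(C)[Si](c1ccccc1)(c1ccccc1)OC[C@@H](C)CCC[C@H](CO[Si](c1ccccc1)(c1ccccc1)C(C)(C)C)[C@@H]1CC[C@@H](C)C2=C1C=C(C(=O)OC)C(=O)O2 | intermediate
23 | 1,1,2-trimethoxyethene | COC=C(OC)OC | starting material
24 | bridged lactone cycloadduct of 22 and 23: 2-oxabicyclo[2.2.2]oct-5-en-3-one with bridgeheads C9 and C6, lactone bridge C9–O–C(=O)–C6, new bridge C7(OMe)2–C8H(OMe), alkene C5=C10, ester on C6, ring B fused at C9–C10; new centres C6, C8, C9 unassigned | CC(C)(C)[Si](c1ccccc1)(c1ccccc1)OC[C@@H](C)CCC[C@H](CO[Si](c1ccccc1)(c1ccccc1)C(C)(C)C)[C@@H]1CC[C@@H](C)C23OC(=O)C(C(=O)OC)(C=C12)C(OC)(OC)C3OC | intermediate (not isolated)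
25 | methyl (5R,8S)-8-{(2S,6S)-1,7-bis[(tert-butyldiphenylsilyl)oxy]-6-methylheptan-2-yl}-3,3,4-trimethoxy-5-methyl-3,4,5,6,7,8-hexahydronaphthalene-2-carboxylate, C4 of this name unassigned | CC(C)(C)[Si](c1ccccc1)(c1ccccc1)OC[C@@H](C)CCC[C@H](CO[Si](c1ccccc1)(c1ccccc1)C(C)(C)C)[C@@H]1CC[C@@H](C)C2=C1C=C(C(=O)OC)C(OC)(OC)C2OC | intermediate (not isolated)
26 | methyl (5R,8S)-8-{(2S,6S)-1,7-bis[(tert-butyldiphenylsilyl)oxy]-6-methylheptan-2-yl}-3,4-dimethoxy-5-methyl-5,6,7,8-tetrahydronaphthalene-2-carboxylate | CC(C)(C)[Si](c1ccccc1)(c1ccccc1)OC[C@@H](C)CCC[C@H](CO[Si](c1ccccc1)(c1ccccc1)C(C)(C)C)[C@@H]1CC[C@@H](C)c2c1cc(C(=O)OC)c(OC)c2OC | intermediate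
27 | methyl (5R,8S)-8-[(2S,6S)-1,7-dihydroxy-6-methylheptan-2-yl]-3,4-dimethoxy-5-methyl-5,6,7,8-tetrahydronaphthalene-2-carboxylate | OC[C@@H](C)CCC[C@H](CO)[C@@H]1CC[C@@H](C)c2c1cc(C(=O)OC)c(OC)c2OC | intermediate
28 | (5R,8S)-8-[(2S,6S)-1,7-dihydroxy-6-methylheptan-2-yl]-3,4-dimethoxy-5-methyl-5,6,7,8-tetrahydronaphthalene-2-carboxylic acid | OC[C@@H](C)CCC[C@H](CO)[C@@H]1CC[C@@H](C)c2c1cc(C(=O)O)c(OC)c2OC | intermediate
29 | (5R,8S)-8-[(2S,6S)-1,7-dihydroxy-6-methylheptan-2-yl]-3,4-dihydroxy-5-methyl-5,6,7,8-tetrahydronaphthalene-2-carboxylic acid | OC[C@@H](C)CCC[C@H](CO)[C@@H]1CC[C@@H](C)c2c1cc(C(=O)O)c(O)c2O | intermediate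
30 | (5R,8S)-8-[(2S,6S)-1,7-diacetoxy-6-methylheptan-2-yl]-3,4-dihydroxy-5-methyl-5,6,7,8-tetrahydronaphthalene-2-carboxylic acid (CNP0245723.2) | CC(=O)OC[C@@H](C)CCC[C@H](COC(C)=O)[C@@H]1CC[C@@H](C)c2c1cc(C(=O)O)c(O)c2O | target

**Step count and risks**
Total step count: 18. Longest linear sequence: 15 steps (steps 1–5, then 9–18, from compound 1); the carvone branch is 13 steps (steps 6–18).

The three steps most likely to fail:

Step 10. The chiral copper hydride may discriminate poorly between the two faces of C11, because its two substituents (a secondary ring carbon and a primary chain) differ less than in typical substrates, giving a mixture of C11 epimers. The fallback drops catalyst control in favour of separation with recycling. Alkene 14 would be hydroborated with 9-BBN and oxidised (NaOH, H2O2) to roughly equal amounts of 16 and its C11 epimer, (2R,6S)-7-[(tert-butyldiphenylsilyl)oxy]-6-methyl-2-[(6R,9R)-6-methyl-1,4-dioxaspiro[4.5]decan-9-yl]heptan-1-ol F1. The two are diastereomers at vicinal centres and should be separable by chromatography. The unwanted epimer would be oxidised with Dess–Martin periodinane and equilibrated at C11 with DBU to the aldehyde mixture, 7-[(tert-butyldiphenylsilyl)oxy]-6-methyl-2-[(6R,9R)-6-methyl-1,4-dioxaspiro[4.5]decan-9-yl]heptanal F2, then reduced with NaBH4 and separated again. The fallback sets out from 14 and returns to the route at 16.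

Step 14. Cycloaddition at the C9 terminus, which is flanked by the C1 methyl group, may be too slow with the trisubstituted ketene acetal, so that thermal decomposition of 23 outruns ring formation. The fallback builds the arene with a smaller partner and adds the C8 oxygen afterwards. Pyrone 22 would be heated with 1,1-dimethoxyethene (toluene, 120–140 °C) to give, after loss of CO2 and methanol, methyl (5R,8S)-8-{(2S,6S)-1,7-bis[(tert-butyldiphenylsilyl)oxy]-6-methylheptan-2-yl}-3-methoxy-5-methyl-5,6,7,8-tetrahydronaphthalene-2-carboxylate F3. Bromination with NBS in MeCN should go to C8, the only activated free position (ortho to the methoxy group, meta to the ester), giving methyl (5R,8S)-4-bromo-8-{(2S,6S)-1,7-bis[(tert-butyldiphenylsilyl)oxy]-6-methylheptan-2-yl}-3-methoxy-5-methyl-5,6,7,8-tetrahydronaphthalene-2-carboxylate F4. Palladium-catalysed C–O coupling with methanol (Pd2(dba)3, tBuBrettPhos, Cs2CO3, MeOH/dioxane, 60 °C) would then install the second methoxy group. The fallback sets out from 22 and returns to the route at 26.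

Step 18. Acyl transfer to the hindered C18 hydroxyl, which sits next to the branched C11, may stall in the enzyme and stop at a monoacetate. The fallback replaces selective acylation by exhaustive acylation and selective de-acylation. Acid 29 would be treated with Ac2O, pyridine and DMAP (the mixed anhydride at C19 hydrolyses on aqueous work-up) to give (5R,8S)-3,4-diacetoxy-8-[(2S,6S)-1,7-diacetoxy-6-methylheptan-2-yl]-5-methyl-5,6,7,8-tetrahydronaphthalene-2-carboxylic acid F5. NH4OAc in MeOH/H2O at 25 °C should then cleave only the two aryl acetates, which are far more labile than primary alkyl acetates. The fallback sets out from 29 and returns to the route at 30.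

**Further compounds**
F1 | step 10 | (2R,6S)-7-[(tert-butyldiphenylsilyl)oxy]-6-methyl-2-[(6R,9R)-6-methyl-1,4-dioxaspiro[4.5]decan-9-yl]heptan-1-ol | CC(C)(C)[Si](c1ccccc1)(c1ccccc1)OC[C@@H](C)CCC[C@@H](CO)[C@@H]1CC[C@@H](C)C2(C1)OCCO2
F2 | step 10 | (6S)-7-[(tert-butyldiphenylsilyl)oxy]-6-methyl-2-[(6R,9R)-6-methyl-1,4-dioxaspiro[4.5]decan-9-yl]heptanal, both C2 epimers | CC(C)(C)[Si](c1ccccc1)(c1ccccc1)OC[C@@H](C)CCCC(C=O)[C@@H]1CC[C@@H](C)C2(C1)OCCO2
F3 | step 14 | methyl (5R,8S)-8-{(2S,6S)-1,7-bis[(tert-butyldiphenylsilyl)oxy]-6-methylheptan-2-yl}-3-methoxy-5-methyl-5,6,7,8-tetrahydronaphthalene-2-carboxylate | CC(C)(C)[Si](c1ccccc1)(c1ccccc1)OC[C@@H](C)CCC[C@H](CO[Si](c1ccccc1)(c1ccccc1)C(C)(C)C)[C@@H]1CC[C@@H](C)c2c1cc(C(=O)OC)c(OC)c2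
F4 | step 14 | methyl (5R,8S)-4-bromo-8-{(2S,6S)-1,7-bis[(tert-butyldiphenylsilyl)oxy]-6-methylheptan-2-yl}-3-methoxy-5-methyl-5,6,7,8-tetrahydronaphthalene-2-carboxylate | CC(C)(C)[Si](c1ccccc1)(c1ccccc1)OC[C@@H](C)CCC[C@H](CO[Si](c1ccccc1)(c1ccccc1)C(C)(C)C)[C@@H]1CC[C@@H](C)c2c1cc(C(=O)OC)c(OC)c2Br
F5 | step 18 | (5R,8S)-3,4-diacetoxy-8-[(2S,6S)-1,7-diacetoxy-6-methylheptan-2-yl]-5-methyl-5,6,7,8-tetrahydronaphthalene-2-carboxylic acid | CC(=O)OC[C@@H](C)CCC[C@H](COC(C)=O)[C@@H]1CC[C@@H](C)c2c1cc(C(=O)O)c(OC(C)=O)c2OC(C)=O
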